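Jd could not bring more Ja to Jg and Jf than Jd itself supplied, and I took one Jd per Ja.

| flask | Ja | Jd | remark | time |
|---|---|---|---|---|
| maple | 20 mM | 42 mM | run made earlier |  |
| ash | 20 mM | 66 mM | run made earlier |  |
| flask | 20 mM | 30.0 mM |  | 8.0 d |

- maple (time / d: Jg / %, Jf / %, Ja / %): 1.25: 60, 3, 20; 2.50: 90, 5, 6; 4.00: 93, 3, 1; 5.00: 92, 9, 2; 6.00: 96, 8, 0; 8.00: 95, 4, 1
- ash (time / d: Jg / %, Jf / %, Ja / %): 0.625: 28, 3, 44; 1.04: 49, 3, 24; 1.67: 76, 5, 9; 3.00: 92, 2, 1; 5.00: 95, 7, 1; 8.00: 97, 7, 3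

(standard deviation of a reading: 2 percentage points)

- given per volume of solution although it is solid: Jd
- at the start none of Jd is in solution

* ratio of Jg to Jf at 5.0 h
* ratio of Jg to Jf at 8.0 d
* which of Jg and Jf there is more of at 8.0 d

So I reckoned 150% for the flask: its ceiling, Jd charged over Ja charged, in percent of the Ja charged. By that reckoning Jd was not the limiting reagent there, so I expected the flask's Ja to end as Jg and Jf, as the readings of maple and ash showed at their latest times. Summed from 3.00 d on, those runs read Jg to Jf as 16.5, and I committed to that for the flask at 8.0 d. For 5.0 h I committed to no figure: the earliest reading, ash at 0.625 d, gives Jg to Jf as 9.33, with Jf at 3% against a scatter of 2 percentage points.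

The forecast gave 4 (range 1.5 to 12) at 5.0 h and 16 (range 9 to 30) at 8.0 d, with Jg ahead, holding that “Jf looks like a direct side branch”.

The flask gave 6.61 and 15.1, with Jg ahead: Jg 93.8%, Jf 6.22%.

    Ja ⇌ Jc (K = 1.80, k = 2.00 × 10⁻⁵ s⁻¹)
    Ja + Jb → Jf (k = 6.80 × 10⁻⁴ L mol⁻¹ s⁻¹)
    Jb + Jc → Jg (k = 0.0230 L mol⁻¹ s⁻¹)
    Jd ⇌ Jb, rate k4*(cs4 - [Jb]) while solid is left; crystals form when [Jb] > cs4 (solubility = 8.80 mM, k = 1.80 × 10⁻⁵ s⁻¹)
    Jb → Je (k = 2.10 × 10⁻⁶ s⁻¹)

In the flask, Jg and Jf together held >99.9%, under the ceiling. The Jd above that need, 10.0 mM, stood at 8.00 d as dissolved Jb 3.46 mM and its product Je 6.54 mM, with solid Jd at 0%. A neighbour flask, otherwise like this one but charged with 7.5 mM of Jd, had the ceiling scaled down to 37.5%. At 8.00 d it held Jg 34.3% and Jf 2.53%, together 36.8%. There Jd stood at 0%, Jb at 0 mM, Ja at 22.6% and Jc at 40.6%.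

The data are calculated for an exercise; scatter was added.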